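**Retrosynthetic overview**
- Last operations: global cleavage of seven methyl ethers and one silyl ether; before that, the dibenzo-p-dioxin ring is closed by intramolecular Ullmann etherification (ring B hydroxyl onto a ring C bromide).
- Ring B enters as 2,3-dibromo-5-methoxy-1,4-benzoquinone: two successive addition–elimination etherifications (ring A phenol first, ring C phenol second), then reduction to the hydroquinone.
- Key disconnection: the biaryl C–C bond of the dibenzofuran. Ring C enters as 2-bromo-6-methoxy-1,4-benzoquinone, whose CH next to C–Br is an enolonium (aryl cation) equivalent attacked by the ring D carbon of a resorcinol diaryl ether (rings D/E). Cyclodehydration closes the furan in the same operation, and the surviving bromine marks the carbon for the dioxin closure.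
- Rings D/E: 5-methoxyresorcinol, bis-MOM ether, ortho-lithiation/oxidation, Ullmann ether with 1-bromo-3,5-dimethoxybenzene.
- Ring order: furan ring (with the C–C bond) first, dioxin ring last; all five benzene rings come from commercial aromatics.

Assumption: the target has no stereocentre (it is achiral), so no stereocontrol is needed; 5,6-dibromovanillin is taken as a purchasable starting material.

**Step 1**
Reactants: 1 5-methoxybenzene-1,3-diol
Product: 2 1-methoxy-3,5-bis(methoxymethoxy)benzene
Conditions: NaH (2.4 equiv), MOMCl (2.4 equiv), DMF, 0 °C to rt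
Reagents that add atoms: chloromethyl methyl ether (MOMCl), COCCl
Why: Williamson-type O-alkylation of both phenoxides installs two MOM ethers that protect the resorcinol and direct the lithiation of step 2.

**Step 2**
Reactants: 2 1-methoxy-3,5-bis(methoxymethoxy)benzene
Product: 3 4-methoxy-2,6-bis(methoxymethoxy)phenol
Conditions: n-BuLi (1.15 equiv), TMEDA, THF, 0 °C; B(OMe)3, −78 °C to rt; then 30% H2O2, AcOH, 0 °C
Reagents that add atoms: hydrogen peroxide, OO
Why: Directed ortho-metalation takes place at the carbon flanked by both OMOM groups (cooperative chelation, most acidic site), and borylation/peroxide oxidation turns C–Li into C–OH.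

**Step 3**
Reactants: 3 4-methoxy-2,6-bis(methoxymethoxy)phenol; 4 1-bromo-3,5-dimethoxybenzene
Product: 5 2-(3,5-dimethoxyphenoxy)-5-methoxy-1,3-bis(methoxymethoxy)benzene
Conditions: CuI (10 mol %), picolinic acid (20 mol %), K3PO4 (2 equiv), DMSO, 90 °C
Reagents that add atoms: none
Why: Ullmann diaryl ether synthesis; the CuI/picolinic acid system couples 2,6-disubstituted phenols with unhindered aryl bromides and gives the ring D–O–ring E ether.

**Step 4**
Reactants: 6 2-bromo-6-methoxyphenol
Product: 7 2-bromo-6-methoxycyclohexa-2,5-diene-1,4-dione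
Conditions: (KSO3)2NO (2.2 equiv), KH2PO4 buffer, H2O/acetone, 0 °C to rt
Reagents that add atoms: potassium nitrosodisulfonate, [K+].[K+].[O]N(S(=O)(=O)[O-])S(=O)(=O)[O-]
Why: Teuber oxidation of a phenol with a free para position gives the para-quinone, which is the reversed-polarity form of ring C.

**Step 5 (key step)**
Reactants: 5 2-(3,5-dimethoxyphenoxy)-5-methoxy-1,3-bis(methoxymethoxy)benzene; 7 2-bromo-6-methoxycyclohexa-2,5-diene-1,4-dione
Product: 10 1-bromo-6-(3,5-dimethoxyphenoxy)-3,9-dimethoxydibenzo[b,d]furan-2,7-diol, via resorcinol diaryl ether 8 (not isolated), via biaryl hydroquinone 9 (not isolated)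
Conditions: HCl (cat.), MeOH, 40 °C, then evaporate; 7 (0.8 equiv, slow addition), TFA (0.2 equiv), AcOH, 20 °C, N2; then TsOH·H2O (0.3 equiv), 70 °C
Reagents that add atoms: none
Why: After MOM removal, quinone 7 acts as the enolonium (aryl cation) equivalent of its hydroquinone, so two carbons that are both innately nucleophilic phenol ortho positions are joined by an acid-promoted quinone–phenol Michael addition; the free-resorcinol ring of 8 (its two reactive CH are equivalent, and it is more nucleophilic than ring E) attacks the CH next to C–Br, because the CH next to C–OMe is a deactivated enol-ether carbon, and mild-acid cyclodehydration through the only free ortho-hydroxyl then closes the furan (methyl ethers do not exchange), leaving Br at C1 and a free OH at C2.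

**Step 6**
Reactants: 10 1-bromo-6-(3,5-dimethoxyphenoxy)-3,9-dimethoxydibenzo[b,d]furan-2,7-diol
Product: 11 1-bromo-7-[(tert-butyldimethylsilyl)oxy]-6-(3,5-dimethoxyphenoxy)-3,9-dimethoxydibenzo[b,d]furan-2-ol
Conditions: TBSCl (1.05 equiv), imidazole (2 equiv), DMF, −10 °C
Reagents that add atoms: tert-butyl(chloro)dimethylsilane (TBSCl), CC(C)(C)[Si](C)(C)Cl
Why: Site-selective silylation; the 7-OH has one ortho substituent, whereas the 2-OH is flanked by Br and OMe and hydrogen-bonded, so only the 2-OH remains as the nucleophile for step 9.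

**Step 7**
Reactants: 12 2,3-dibromo-4-hydroxy-5-methoxybenzaldehyde (5,6-dibromovanillin)
Product: 14 2,3-dibromo-5-methoxycyclohexa-2,5-diene-1,4-dione, via dibromohydroquinone 13 (not isolated)
Conditions: 30% H2O2 (1.05 equiv), NaOH (1.1 equiv), H2O/THF, 0 °C to rt, N2; then HCl to pH 1, FeCl3 (2.2 equiv), 0 °C
Reagents that add atoms: hydrogen peroxide, OO
Why: Dakin oxidation (aryl migration favoured by the para-phenoxide) converts CHO into OH, and FeCl3 oxidises the resulting hydroquinone to the quinone in the same pot.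

**Step 8**
Reactants: 14 2,3-dibromo-5-methoxycyclohexa-2,5-diene-1,4-dione; 15 3,5-dimethoxyphenol
Product: 16 3-bromo-2-(3,5-dimethoxyphenoxy)-5-methoxycyclohexa-2,5-diene-1,4-dione
Conditions: K2CO3 (1.05 equiv), MeCN, −10 °C to 0 °C
Reagents that add atoms: none
Why: Addition–elimination on a haloquinone; the phenoxide adds β to the more electrophilic carbonyl (the one next to C–OMe, which is not a vinylogous ester), so the bromine para to the methoxy carbon is replaced, as in amine additions to methoxyquinones, and this places ring A correctly on ring B.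

**Step 9**
Reactants: 11 1-bromo-7-[(tert-butyldimethylsilyl)oxy]-6-(3,5-dimethoxyphenoxy)-3,9-dimethoxydibenzo[b,d]furan-2-ol; 16 3-bromo-2-(3,5-dimethoxyphenoxy)-5-methoxycyclohexa-2,5-diene-1,4-dione
Product: 18 2-({1-bromo-7-[(tert-butyldimethylsilyl)oxy]-6-(3,5-dimethoxyphenoxy)-3,9-dimethoxydibenzo[b,d]furan-2-yl}oxy)-3-(3,5-dimethoxyphenoxy)-6-methoxybenzene-1,4-diol, via diaryloxyquinone 17 (not isolated)
Conditions: NaH (1.0 equiv), THF, 0 °C; add 16, THF/DMF, 0 °C to rt; then Na2S2O4, H2O/THF, rt
Reagents that add atoms: none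
Why: A second addition–elimination displaces the remaining bromide irreversibly (attack at the aryloxy carbon is reversible and re-expels the less basic, hindered phenoxide of 11) and forms the crowded ring C–O–ring B ether without a metal, and dithionite reduction then frees the hydroquinone hydroxyl needed for ring closure.

**Step 10**
Reactants: 18 2-({1-bromo-7-[(tert-butyldimethylsilyl)oxy]-6-(3,5-dimethoxyphenoxy)-3,9-dimethoxydibenzo[b,d]furan-2-yl}oxy)-3-(3,5-dimethoxyphenoxy)-6-methoxybenzene-1,4-diol
Product: 19 hepta-O-methyl mono-O-TBS phlorofucofuroeckol A (free OH on ring B beside the ring A ether; OTBS on ring D beside the ring E ether)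
Conditions: CuI (20 mol %), N,N-dimethylglycine (40 mol %), Cs2CO3 (2.5 equiv), degassed 1,4-dioxane, 100 °C, Ar
Reagents that add atoms: none
Why: Intramolecular Ullmann etherification closes the six-membered dioxin ring between the ring B hydroxyl next to the new ether and the ring C bromide, in the only possible orientation; the other hydroquinone hydroxyl has no halide within reach.

**Step 11**
Reactants: 19 hepta-O-methyl mono-O-TBS phlorofucofuroeckol A
Product: 20 phlorofucofuroeckol A
Conditions: BBr3 (20 equiv), CH2Cl2, −78 °C to rt, 16 h; then H2O, 0 °C, Ar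
Reagents that add atoms: none
Why: Lewis-acid ether cleavage; bromide attacks the methyl groups of the seven boron-complexed aryl methyl ethers and the silicon of the silyl ether, while the diaryl ether, dioxin and furan C–O bonds (aryl on both sides) are untouched.

**Compound list**
1 | 5-methoxybenzene-1,3-diol | COc1cc(O)cc(O)c1 | starting material
2 | 1-methoxy-3,5-bis(methoxymethoxy)benzene | COCOc1cc(OC)cc(OCOC)c1 | intermediate
3 | 4-methoxy-2,6-bis(methoxymethoxy)phenol | COCOc1cc(OC)cc(OCOC)c1O | intermediate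
4 | 1-bromo-3,5-dimethoxybenzene | COc1cc(Br)cc(OC)c1 | starting material
5 | 2-(3,5-dimethoxyphenoxy)-5-methoxy-1,3-bis(methoxymethoxy)benzene | COCOc1cc(OC)cc(OCOC)c1Oc1cc(OC)cc(OC)c1 | intermediate
6 | 2-bromo-6-methoxyphenol | COc1cccc(Br)c1O | starting material
7 | 2-bromo-6-methoxycyclohexa-2,5-diene-1,4-dione | COC1=CC(=O)C=C(Br)C1=O | intermediate
8 | 2-(3,5-dimethoxyphenoxy)-5-methoxybenzene-1,3-diol | COc1cc(O)c(Oc2cc(OC)cc(OC)c2)c(O)c1 | intermediate
9 | 6-bromo-3'-(3,5-dimethoxyphenoxy)-4,6'-dimethoxy-[1,1'-biphenyl]-2,2',4',5-tetrol | COc1cc(O)c(c(Br)c1O)-c1c(O)c(Oc2cc(OC)cc(OC)c2)c(O)cc1OC | intermediate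
10 | 1-bromo-6-(3,5-dimethoxyphenoxy)-3,9-dimethoxydibenzo[b,d]furan-2,7-diol | COc1cc2oc3c(Oc4cc(OC)cc(OC)c4)c(O)cc(OC)c3c2c(Br)c1O | intermediate
11 | 1-bromo-7-[(tert-butyldimethylsilyl)oxy]-6-(3,5-dimethoxyphenoxy)-3,9-dimethoxydibenzo[b,d]furan-2-ol | COc1cc2oc3c(Oc4cc(OC)cc(OC)c4)c(O[Si](C)(C)C(C)(C)C)cc(OC)c3c2c(Br)c1O | intermediate
12 | 2,3-dibromo-4-hydroxy-5-methoxybenzaldehyde (5,6-dibromovanillin) | COc1cc(C=O)c(Br)c(Br)c1O | starting material
13 | 2,3-dibromo-5-methoxybenzene-1,4-diol | COc1cc(O)c(Br)c(Br)c1O | intermediate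
14 | 2,3-dibromo-5-methoxycyclohexa-2,5-diene-1,4-dione | COC1=CC(=O)C(Br)=C(Br)C1=O | intermediate
15 | 3,5-dimethoxyphenol | COc1cc(O)cc(OC)c1 | starting material
16 | 3-bromo-2-(3,5-dimethoxyphenoxy)-5-methoxycyclohexa-2,5-diene-1,4-dione | COC1=CC(=O)C(Oc2cc(OC)cc(OC)c2)=C(Br)C1=O | intermediate
17 | 3-({1-bromo-7-[(tert-butyldimethylsilyl)oxy]-6-(3,5-dimethoxyphenoxy)-3,9-dimethoxydibenzo[b,d]furan-2-yl}oxy)-2-(3,5-dimethoxyphenoxy)-5-methoxycyclohexa-2,5-diene-1,4-dione | COC1=CC(=O)C(Oc2cc(OC)cc(OC)c2)=C(Oc2c(OC)cc3oc4c(Oc5cc(OC)cc(OC)c5)c(O[Si](C)(C)C(C)(C)C)cc(OC)c4c3c2Br)C1=O | intermediate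
18 | 2-({1-bromo-7-[(tert-butyldimethylsilyl)oxy]-6-(3,5-dimethoxyphenoxy)-3,9-dimethoxydibenzo[b,d]furan-2-yl}oxy)-3-(3,5-dimethoxyphenoxy)-6-methoxybenzene-1,4-diol | COc1cc(O)c(Oc2cc(OC)cc(OC)c2)c(Oc2c(OC)cc3oc4c(Oc5cc(OC)cc(OC)c5)c(O[Si](C)(C)C(C)(C)C)cc(OC)c4c3c2Br)c1O | intermediate
19 | hepta-O-methyl mono-O-TBS phlorofucofuroeckol A (free OH on ring B beside the ring A ether; OTBS on ring D beside the ring E ether) | COc1cc(OC)cc(Oc2c(O)cc(OC)c3c2Oc2c(OC)cc4oc5c(Oc6cc(OC)cc(OC)c6)c(O[Si](C)(C)C(C)(C)C)cc(OC)c5c4c2O3)c1 | intermediate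
20 | phlorofucofuroeckol A | Oc1cc(O)cc(Oc2c(O)cc(O)c3c2Oc2c(O)cc4oc5c(Oc6cc(O)cc(O)c6)c(O)cc(O)c5c4c2O3)c1 | target

**Step count**
Total: 11 steps. Longest linear sequence: 8 steps (1, 2, 3, 5, 6, 9, 10, 11).

**Steps most likely to fail, with fallbacks**

Step 5 (key annulation). Risks: arylation on ring E instead of ring D, redox exchange between adduct and quinone, or closure with loss of methanol instead of water. The fallback makes the same biaryl bond by cross-coupling and sets out from 5 and 14. Compound 5 is lithiated between OMOM and OMe of the central ring (n-BuLi, THF, 0 °C) and quenched with B(OiPr)3 to give the boronic acid F1. Suzuki–Miyaura coupling of F1 with dibromoquinone 14 at its more electrophilic C–Br, the one para to OMe (Pd(OAc)2, SPhos, K3PO4, toluene/H2O, 60 °C), gives the arylquinone F2. Reduction with Na2S2O4 and MOM removal with HCl/MeOH return to the biaryl hydroquinone 9, now isolated, which TsOH closes to 10.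

Step 9 (second substitution on the aryloxy-bromoquinone). Risks: exchange of the ring A aryloxy group, or electron transfer from the electron-rich phenoxide to the quinone. The fallback avoids quinone substitution and sets out from 12, 15 and 11. Copper-catalysed etherification of 12 with 15 at the bromide ortho to the aldehyde (CuI, N,N-dimethylglycine, Cs2CO3, dioxane, 100 °C) gives the aldehyde F3, whose formyl group is a masked ring B hydroxyl. Head-to-tail double Ullmann condensation of the two ortho-bromophenols 11 and F3 (F3 in excess; CuI, 2,2,6,6-tetramethylheptane-3,5-dione, Cs2CO3, NMP, 120 °C) gives the dibenzodioxin aldehyde F4 in the single possible cross orientation. Dakin oxidation (mCPBA, CH2Cl2; then NaHCO3, MeOH/H2O, 0 °C) comes back to the route at 19.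

Step 10 (Ullmann closure on an air-sensitive hydroquinone next to a hindered bromide). Risks: hydroquinone oxidation and protodebromination. The fallback sets out from 18. The unhindered ring B hydroxyl is silylated (TBSCl, imidazole, DMF, 0 °C) to give the bis-silyl bromophenol F5. The dioxin is then closed by palladium-catalysed C–O coupling (Pd(OAc)2, tBuXPhos, K3PO4, toluene, 100 °C) to give the bis-silyl pentacycle F6. BBr3 cleaves seven methyl ethers and both silyl ethers, so the fallback comes back to the route at 20.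

**Further compounds**
F1 | step 5 | [3-(3,5-dimethoxyphenoxy)-6-methoxy-2,4-bis(methoxymethoxy)phenyl]boronic acid | COCOc1cc(OC)c(B(O)O)c(OCOC)c1Oc1cc(OC)cc(OC)c1
F2 | step 5 | 3-bromo-2-[3-(3,5-dimethoxyphenoxy)-6-methoxy-2,4-bis(methoxymethoxy)phenyl]-5-methoxycyclohexa-2,5-diene-1,4-dione | COC1=CC(=O)C(c2c(OCOC)c(Oc3cc(OC)cc(OC)c3)c(OCOC)cc2OC)=C(Br)C1=O
F3 | step 9 | 3-bromo-2-(3,5-dimethoxyphenoxy)-4-hydroxy-5-methoxybenzaldehyde | COc1cc(C=O)c(Oc2cc(OC)cc(OC)c2)c(Br)c1O
F4 | step 9 | analogue of 19 with CHO in place of the free ring B hydroxyl | COc1cc(OC)cc(Oc2c(C=O)cc(OC)c3c2Oc2c(OC)cc4oc5c(Oc6cc(OC)cc(OC)c6)c(O[Si](C)(C)C(C)(C)C)cc(OC)c5c4c2O3)c1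
F5 | step 10 | 2-({1-bromo-7-[(tert-butyldimethylsilyl)oxy]-6-(3,5-dimethoxyphenoxy)-3,9-dimethoxydibenzo[b,d]furan-2-yl}oxy)-4-[(tert-butyldimethylsilyl)oxy]-3-(3,5-dimethoxyphenoxy)-6-methoxyphenol | COc1cc(O[Si](C)(C)C(C)(C)C)c(Oc2cc(OC)cc(OC)c2)c(Oc2c(OC)cc3oc4c(Oc5cc(OC)cc(OC)c5)c(O[Si](C)(C)C(C)(C)C)cc(OC)c4c3c2Br)c1O
F6 | step 10 | hepta-O-methyl bis-O-TBS phlorofucofuroeckol A (OTBS on ring B beside the ring A ether; OTBS on ring D beside the ring E ether) | COc1cc(OC)cc(Oc2c(O[Si](C)(C)C(C)(C)C)cc(OC)c3c2Oc2c(OC)cc4oc5c(Oc6cc(OC)cc(OC)c6)c(O[Si](C)(C)C(C)(C)C)cc(OC)c5c4c2O3)c1
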